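**Plan**
- Retrosynthesis: after loss of the O-protecting groups, unit 1 (the 5,7-dihydroxyflavanone) is cut at C2–C1' (aryl transfer from boron to a 5,7-diacetoxychromone). The aryl–O bond of the diaryl ether on ring B of unit 1 is cut back to syringaldehyde and an arylboronic acid.
- Unit 2 (the flavanone with the aryloxy group at C6) is cut at O1–C8a and C4–C4a. These two ring-C bonds leave ring A from adjacent carbons, C4a beside the C5 oxygen and C8a beside the unsubstituted C8. That is the pattern of a 3-alkoxyaryne, which takes an alkoxide at the remote carbon and leaves the carbanion next to the alkoxy group.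
- Forward order: diaryl ether; symmetrical 4-aryloxy-3,5-bis(MOM)phenol and its ortho-silyl triflate; ring C of unit 2 by aryne annulation with a (3S)-β-silyloxy Weinreb amide; chloride to boronic acid; unit 1 completed by conjugate addition to the preformed chromone; global deprotection.
- Stereochemistry: C2 of unit 2 comes from Noyori transfer hydrogenation of a β-keto ester and is carried through with its C–O bond intact. C2 of unit 1 is set by the chiral pyridine-oxazoline ligand in the palladium-catalysed conjugate addition.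

Key step: step 13

Assumption: (R)-t-BuPyOx is taken to deliver the aryl group to the chromone face that gives 2S, by analogy with the facial sense this ligand class shows with β-substituted cyclic enones; if the sense proves opposite, the (S)-ligand is used.

**Route**

Step 1
Reactants: 1 syringaldehyde; 2 4-chlorophenylboronic acid
Product: 3 4-(4-chlorophenoxy)-3,5-dimethoxybenzaldehyde
Conditions: Cu(OAc)2 (0.2 equiv), pyridine, 4 Å MS, O2 (1 atm), CH2Cl2, 23 °C
Reagents that add atoms: none
Why: Chan–Lam oxidative C–O coupling is known to accept di-ortho-substituted phenols and leaves the aldehyde and the aryl chloride untouched.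

Step 2
Reactants: 3 4-(4-chlorophenoxy)-3,5-dimethoxybenzaldehyde
Product: 4 4-(4-chlorophenoxy)-3,5-dihydroxybenzaldehyde
Conditions: BBr3, CH2Cl2, −78 → 0 °C; then H2O
Reagents that add atoms: none
Why: Lewis-acid demethylation of aryl methyl ethers with BBr3 spares the diaryl ether and the aryl chloride, and the aldehyde is returned on hydrolysis.

Step 3
Reactants: 4 4-(4-chlorophenoxy)-3,5-dihydroxybenzaldehyde
Product: 5 4-(4-chlorophenoxy)-3,5-bis(methoxymethoxy)benzaldehyde
Conditions: MOMCl, i-Pr2NEt, CH2Cl2, 0 → 23 °C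
Reagents that add atoms: chloromethyl methyl ether, COCCl
Why: O-alkylation of both phenols (MOM protection) installs acetals that survive organolithium, fluoride and palladium steps and come off with acid at the end.

Step 4
Reactants: 5 4-(4-chlorophenoxy)-3,5-bis(methoxymethoxy)benzaldehyde
Product: 7 4-(4-chlorophenoxy)-3,5-bis(methoxymethoxy)phenol, via aryl formate 6 (not isolated)
Conditions: mCPBA, CH2Cl2, 0 → 23 °C; then Et3N, MeOH, 23 °C
Reagents that add atoms: 3-chloroperbenzoic acid, O=C(OO)c1cccc(Cl)c1
Why: Baeyer–Villiger (Dakin-type) oxidation, in which the electron-rich aryl group migrates, followed by mild methanolysis of the formate, as for 3,4,5-trialkoxybenzaldehydes.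

Step 5
Reactants: 7 4-(4-chlorophenoxy)-3,5-bis(methoxymethoxy)phenol
Product: 8 4-(4-chlorophenoxy)-3,5-bis(methoxymethoxy)phenyl N-isopropylcarbamate
Conditions: i-PrNCO, Et3N (cat.), CH2Cl2, 23 °C
Reagents that add atoms: isopropyl isocyanate, CC(C)N=C=O
Why: Amine-catalysed addition of the phenol to the isocyanate gives the secondary carbamate, a removable ortho-directing group.

Step 6
Reactants: 8 4-(4-chlorophenoxy)-3,5-bis(methoxymethoxy)phenyl N-isopropylcarbamate
Product: 12 4-(4-chlorophenoxy)-3,5-bis(methoxymethoxy)-2-(trimethylsilyl)phenyl N-isopropylcarbamate, via N-silyl carbamate 9 (not isolated), via aryllithium 10 (not isolated), via disilyl carbamate 11 (not isolated)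
Conditions: TBSOTf, TMEDA, Et2O, 0 → 23 °C; n-BuLi, TMEDA, −78 °C; TMSCl, −78 → 23 °C; aq. NaHSO4
Reagents that add atoms: chlorotrimethylsilane, C[Si](C)(C)Cl
Why: Directed ortho-metalation: the N-silylated carbamate and the neighbouring MOM ether direct n-BuLi/TMEDA to the only ring-A C–H (two equivalent sites by symmetry) at a temperature where the aryl chloride is inert, and TMSCl traps the aryllithium.

Step 7
Reactants: 12 4-(4-chlorophenoxy)-3,5-bis(methoxymethoxy)-2-(trimethylsilyl)phenyl N-isopropylcarbamate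
Product: 14 4-(4-chlorophenoxy)-3,5-bis(methoxymethoxy)-2-(trimethylsilyl)phenyl trifluoromethanesulfonate, via silyl phenol 13 (not isolated)
Conditions: DBU, Et2NH, MeCN, 40 °C; then PhNTf2, 23 °C
Reagents that add atoms: N-phenylbis(trifluoromethanesulfonimide), O=S(=O)(N(c1ccccc1)S(=O)(=O)C(F)(F)F)C(F)(F)F
Why: E1cB loss of isopropyl isocyanate (scavenged by Et2NH) frees the phenoxide, which is sulfonylated in the same pot, the standard carbamate route to ortho-silylaryl triflates.

Step 8
Reactants: 15 4-hydroxyacetophenone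
Product: 16 4-(methoxymethoxy)acetophenone
Conditions: MOMCl, i-Pr2NEt, CH2Cl2, 0 → 23 °C
Reagents that add atoms: chloromethyl methyl ether, COCCl
Why: MOM protection of the phenol, matching the protecting groups of ring A so that one acid step clears all of them.

Step 9
Reactants: 16 4-(methoxymethoxy)acetophenone
Product: 17 ethyl 3-[4-(methoxymethoxy)phenyl]-3-oxopropanoate
Conditions: NaH, (EtO)2CO, THF, 65 °C; then AcOH
Reagents that add atoms: diethyl carbonate, CCOC(=O)OCC
Why: Crossed Claisen condensation of the methyl ketone with diethyl carbonate, driven by formation of the β-keto ester enolate.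

Step 10
Reactants: 17 ethyl 3-[4-(methoxymethoxy)phenyl]-3-oxopropanoate
Product: 18 ethyl (3S)-3-hydroxy-3-[4-(methoxymethoxy)phenyl]propanoate
Conditions: RuCl[(S,S)-TsDPEN](p-cymene) (1 mol%), HCO2H/Et3N (5:2), EtOAc, 30 °C
Reagents that add atoms: none
Why: Noyori asymmetric transfer hydrogenation of an aryl ketone: the (S,S)-catalyst delivers hydride to the face that gives the (S)-benzylic alcohol, the same spatial sense as for acetophenone.

Step 11
Reactants: 18 ethyl (3S)-3-hydroxy-3-[4-(methoxymethoxy)phenyl]propanoate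
Product: 19 (3S)-3-hydroxy-N-methoxy-N-methyl-3-[4-(methoxymethoxy)phenyl]propanamide
Conditions: MeNH(OMe)·HCl, i-PrMgCl, THF, −20 → 0 °C
Reagents that add atoms: N,O-dimethylhydroxylamine hydrochloride, CNOC.Cl
Why: Weinreb amidation of the ester with the chloromagnesium amide made in the flask; the magnesium alkoxide of the β-hydroxyl does not undergo retro-aldol at this temperature and C3 is untouched.

Step 12
Reactants: 19 (3S)-3-hydroxy-N-methoxy-N-methyl-3-[4-(methoxymethoxy)phenyl]propanamide
Product: 20 (3S)-N-methoxy-N-methyl-3-[4-(methoxymethoxy)phenyl]-3-(trimethylsilyloxy)propanamide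
Conditions: TMSCl, imidazole, CH2Cl2, 0 °C
Reagents that add atoms: chlorotrimethylsilane, C[Si](C)(C)Cl
Why: Silylation of the secondary alcohol gives a fluoride-labile mask from which the alkoxide can be released without any O–H in the flask.

Step 13
Reactants: 14 4-(4-chlorophenoxy)-3,5-bis(methoxymethoxy)-2-(trimethylsilyl)phenyl trifluoromethanesulfonate; 20 (3S)-N-methoxy-N-methyl-3-[4-(methoxymethoxy)phenyl]-3-(trimethylsilyloxy)propanamide (1.3 equiv)
Product: 24 (2S)-6-(4-chlorophenoxy)-5,7-bis(methoxymethoxy)-2-[4-(methoxymethoxy)phenyl]chroman-4-one, via cesium alkoxide 21 (not isolated), via aryne 22 (not isolated), via hemiaminal alkoxide 23 (not isolated)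
Conditions: CsF, 18-crown-6, THF, 0 → 23 °C; then AcOH, 0 °C
Reagents that add atoms: none
Why: Proposed new method: fluoride removes the silyl group from triflate 14 (1,2-elimination to aryne 22) and from ether 20 (alkoxide 21) in a medium free of O–H; the alkoxide adds to the aryne carbon remote from the flanking MOM ether (the future C8a), and the aryl anion left at C4a attacks the Weinreb amide to give the tetrahedral alkoxide 23, which releases the C4 ketone only on the acetic acid quench. The closest known reaction types are the CsF-mediated annulation of arynes with salicylates to xanthones and aryne O-arylations followed by intramolecular acyl capture of the aryl anion; an aliphatic alkoxide with a β-amide has not been used in this way. Ring C closes by 6-exo-trig attack of the C4a carbanion on the amide carbonyl after intermolecular formation of O1–C8a. No stereocentre is created: C2 comes from alcohol 19 and keeps its configuration because only its O–Si bond is broken, and holding C4 as the hemiaminal alkoxide until the quench keeps the C3 enolate, and with it retro-oxa-Michael opening of ring C, out of reach. The selectivity needed is regiochemical (oxygen at C8a, acyl at C4a); it is secured by the inductive and distorting effect of the C5 alkoxy group of the 3-alkoxyaryne and by the hindered flank of that carbon, and the twofold symmetry of phenol 7 allows only one aryne. The silyl ether and the amide are chosen because a free hydroxyl would hand its proton back to the aryl anion (plain O–H insertion) and an ester would release a basic alkoxide beside a base-labile flavanone.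

Step 14
Reactants: 24 (2S)-6-(4-chlorophenoxy)-5,7-bis(methoxymethoxy)-2-[4-(methoxymethoxy)phenyl]chroman-4-one
Product: 25 (2S)-5,7-bis(methoxymethoxy)-2-[4-(methoxymethoxy)phenyl]-6-[4-(4,4,5,5-tetramethyl-1,3,2-dioxaborolan-2-yl)phenoxy]chroman-4-one
Conditions: B2pin2, Pd2(dba)3, XPhos, KOAc, 1,4-dioxane, 90 °C
Reagents that add atoms: bis(pinacolato)diboron, CC1(C)OB(B2OC(C)(C)C(C)(C)O2)OC1(C)C
Why: Miyaura borylation: XPhos-ligated zerovalent palladium inserts into the electron-rich aryl chloride, and the weak base KOAc is used to spare the base-labile C2 centre.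

Step 15
Reactants: 25 (2S)-5,7-bis(methoxymethoxy)-2-[4-(methoxymethoxy)phenyl]-6-[4-(4,4,5,5-tetramethyl-1,3,2-dioxaborolan-2-yl)phenoxy]chroman-4-one
Product: 26 [4-({(2S)-5,7-bis(methoxymethoxy)-2-[4-(methoxymethoxy)phenyl]-4-oxochroman-6-yl}oxy)phenyl]boronic acid
Conditions: NaIO4, NH4OAc, acetone/H2O, 23 °C
Reagents that add atoms: water, O
Why: Oxidative cleavage of the pinacol released in the hydrolysis equilibrium frees the boronic acid under buffered neutral conditions that leave MOM ethers, ketone and C2 alone.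

Step 16
Reactants: 27 5,7-dihydroxy-4H-chromen-4-one
Product: 28 4-oxo-4H-chromene-5,7-diyl diacetate
Conditions: Ac2O, pyridine, DMAP (cat.), 23 °C
Reagents that add atoms: acetic anhydride, CC(=O)OC(C)=O
Why: Acylation of both phenols, including the chelated 5-OH; acyloxy groups, unlike alkoxy groups, keep the chromone electrophilic and are removed by the same acid as the MOM ethers.

Step 17
Reactants: 26 [4-({(2S)-5,7-bis(methoxymethoxy)-2-[4-(methoxymethoxy)phenyl]-4-oxochroman-6-yl}oxy)phenyl]boronic acid; 28 4-oxo-4H-chromene-5,7-diyl diacetate (2 equiv)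
Product: 29 (2S)-2-[4-({(2S)-5,7-bis(methoxymethoxy)-2-[4-(methoxymethoxy)phenyl]-4-oxochroman-6-yl}oxy)phenyl]-4-oxochroman-5,7-diyl diacetate
Conditions: Pd(OCOCF3)2 (10 mol%), (R)-t-BuPyOx (12 mol%), NH4PF6, H2O, ClCH2CH2Cl, 60 °C
Reagents that add atoms: none
Why: Palladium-catalysed asymmetric conjugate addition of an arylboronic acid to a chromone: a cationic aryl complex of divalent palladium inserts the C2=C3 bond on the face left open by the tert-butyl oxazoline and the enolate is protonated, which sets C2 of unit 1 as S under ligand control, independent of the remote C2 of unit 2.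

Step 18
Reactants: 29 (2S)-2-[4-({(2S)-5,7-bis(methoxymethoxy)-2-[4-(methoxymethoxy)phenyl]-4-oxochroman-6-yl}oxy)phenyl]-4-oxochroman-5,7-diyl diacetate
Product: 30 (2S)-5,7-dihydroxy-6-{4-[(2S)-5,7-dihydroxy-4-oxochroman-2-yl]phenoxy}-2-(4-hydroxyphenyl)chroman-4-one (CNP0184214.1)
Conditions: HCl, MeOH, 50 °C
Reagents that add atoms: none
Why: Acid-catalysed acetal exchange and transesterification in methanol remove the three MOM ethers and both acetates, and acid at this temperature does not open ring C, so both C2 centres are kept.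

**Compound list**

1 | syringaldehyde (4-hydroxy-3,5-dimethoxybenzaldehyde) | COc1cc(C=O)cc(OC)c1O | starting material
2 | 4-chlorophenylboronic acid | OB(O)c1ccc(Cl)cc1 | starting material
3 | 4-(4-chlorophenoxy)-3,5-dimethoxybenzaldehyde | COc1cc(C=O)cc(OC)c1Oc1ccc(Cl)cc1 | intermediate
4 | 4-(4-chlorophenoxy)-3,5-dihydroxybenzaldehyde | O=Cc1cc(O)c(Oc2ccc(Cl)cc2)c(O)c1 | intermediate
5 | 4-(4-chlorophenoxy)-3,5-bis(methoxymethoxy)benzaldehyde | COCOc1cc(C=O)cc(OCOC)c1Oc1ccc(Cl)cc1 | intermediate
6 | 4-(4-chlorophenoxy)-3,5-bis(methoxymethoxy)phenyl formate | O=COc1cc(OCOC)c(Oc2ccc(Cl)cc2)c(OCOC)c1 | intermediate (not isolated)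
7 | 4-(4-chlorophenoxy)-3,5-bis(methoxymethoxy)phenol | COCOc1cc(O)cc(OCOC)c1Oc1ccc(Cl)cc1 | intermediate
8 | 4-(4-chlorophenoxy)-3,5-bis(methoxymethoxy)phenyl N-isopropylcarbamate | CC(C)NC(=O)Oc1cc(OCOC)c(Oc2ccc(Cl)cc2)c(OCOC)c1 | intermediate
9 | 4-(4-chlorophenoxy)-3,5-bis(methoxymethoxy)phenyl N-(tert-butyldimethylsilyl)-N-isopropylcarbamate | CC(C)N(C(=O)Oc1cc(OCOC)c(Oc2ccc(Cl)cc2)c(OCOC)c1)[Si](C)(C)C(C)(C)C | intermediate (not isolated)
10 | 2-lithio derivative of 9 (lithium at the ring carbon between the carbamate oxygen and a MOM ether) | CC(C)N(C(=O)Oc1cc(OCOC)c(Oc2ccc(Cl)cc2)c(OCOC)c1[Li])[Si](C)(C)C(C)(C)C | intermediate (not isolated)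
11 | 4-(4-chlorophenoxy)-3,5-bis(methoxymethoxy)-2-(trimethylsilyl)phenyl N-(tert-butyldimethylsilyl)-N-isopropylcarbamate | CC(C)N(C(=O)Oc1cc(OCOC)c(Oc2ccc(Cl)cc2)c(OCOC)c1[Si](C)(C)C)[Si](C)(C)C(C)(C)C | intermediate (not isolated)
12 | 4-(4-chlorophenoxy)-3,5-bis(methoxymethoxy)-2-(trimethylsilyl)phenyl N-isopropylcarbamate | CC(C)NC(=O)Oc1cc(OCOC)c(Oc2ccc(Cl)cc2)c(OCOC)c1[Si](C)(C)C | intermediate
13 | 4-(4-chlorophenoxy)-3,5-bis(methoxymethoxy)-2-(trimethylsilyl)phenol | C[Si](C)(C)c1c(O)cc(OCOC)c(Oc2ccc(Cl)cc2)c1OCOC | intermediate (not isolated)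
14 | 4-(4-chlorophenoxy)-3,5-bis(methoxymethoxy)-2-(trimethylsilyl)phenyl trifluoromethanesulfonate | C[Si](C)(C)c1c(OS(=O)(=O)C(F)(F)F)cc(OCOC)c(Oc2ccc(Cl)cc2)c1OCOC | intermediate
15 | 4-hydroxyacetophenone | CC(=O)c1ccc(O)cc1 | starting material
16 | 4-(methoxymethoxy)acetophenone | CC(=O)c1ccc(OCOC)cc1 | intermediate
17 | ethyl 3-[4-(methoxymethoxy)phenyl]-3-oxopropanoate | CCOC(=O)CC(=O)c1ccc(OCOC)cc1 | intermediate
18 | ethyl (3S)-3-hydroxy-3-[4-(methoxymethoxy)phenyl]propanoate | CCOC(=O)C[C@H](O)c1ccc(OCOC)cc1 | intermediate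
19 | (3S)-3-hydroxy-N-methoxy-N-methyl-3-[4-(methoxymethoxy)phenyl]propanamide | CON(C)C(=O)C[C@H](O)c1ccc(OCOC)cc1 | intermediate
20 | (3S)-N-methoxy-N-methyl-3-[4-(methoxymethoxy)phenyl]-3-(trimethylsilyloxy)propanamide | CON(C)C(=O)C[C@H](O[Si](C)(C)C)c1ccc(OCOC)cc1 | intermediate
21 | cesium (1S)-3-[methoxy(methyl)amino]-1-[4-(methoxymethoxy)phenyl]-3-oxopropan-1-olate | CON(C)C(=O)C[C@H]([O-])c1ccc(OCOC)cc1.[Cs+] | intermediate (not isolated)
22 | 4-(4-chlorophenoxy)-3,5-bis(methoxymethoxy)-1,2-didehydrobenzene (aryne) | COCOC1=C(Oc2ccc(Cl)cc2)C(OCOC)=CC#C1 | intermediate (not isolated)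
23 | cesium (2S)-6-(4-chlorophenoxy)-4-[methoxy(methyl)amino]-5,7-bis(methoxymethoxy)-2-[4-(methoxymethoxy)phenyl]chroman-4-olate (C4 epimers) | CON(C)C1([O-])C[C@@H](c2ccc(OCOC)cc2)Oc2cc(OCOC)c(Oc3ccc(Cl)cc3)c(OCOC)c21.[Cs+] | intermediate (not isolated)
24 | (2S)-6-(4-chlorophenoxy)-5,7-bis(methoxymethoxy)-2-[4-(methoxymethoxy)phenyl]chroman-4-one | O=C1C[C@@H](c2ccc(OCOC)cc2)Oc2cc(OCOC)c(Oc3ccc(Cl)cc3)c(OCOC)c21 | intermediate
25 | (2S)-5,7-bis(methoxymethoxy)-2-[4-(methoxymethoxy)phenyl]-6-[4-(4,4,5,5-tetramethyl-1,3,2-dioxaborolan-2-yl)phenoxy]chroman-4-one | O=C1C[C@@H](c2ccc(OCOC)cc2)Oc2cc(OCOC)c(Oc3ccc(B4OC(C)(C)C(C)(C)O4)cc3)c(OCOC)c21 | intermediate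
26 | [4-({(2S)-5,7-bis(methoxymethoxy)-2-[4-(methoxymethoxy)phenyl]-4-oxochroman-6-yl}oxy)phenyl]boronic acid | O=C1C[C@@H](c2ccc(OCOC)cc2)Oc2cc(OCOC)c(Oc3ccc(B(O)O)cc3)c(OCOC)c21 | intermediate
27 | 5,7-dihydroxy-4H-chromen-4-one | O=c1ccoc2cc(O)cc(O)c12 | starting material
28 | 4-oxo-4H-chromene-5,7-diyl diacetate | CC(=O)Oc1cc(OC(C)=O)c2c(=O)ccoc2c1 | intermediate
29 | (2S)-2-[4-({(2S)-5,7-bis(methoxymethoxy)-2-[4-(methoxymethoxy)phenyl]-4-oxochroman-6-yl}oxy)phenyl]-4-oxochroman-5,7-diyl diacetate | O=C1C[C@@H](c2ccc(Oc3c(OCOC)cc4c(c3OCOC)C(=O)C[C@@H](c3ccc(OCOC)cc3)O4)cc2)Oc2cc(OC(C)=O)cc(OC(C)=O)c21 | intermediate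
30 | (2S)-5,7-dihydroxy-6-{4-[(2S)-5,7-dihydroxy-4-oxochroman-2-yl]phenoxy}-2-(4-hydroxyphenyl)chroman-4-one | O=C1C[C@@H](c2ccc(Oc3c(O)cc4c(c3O)C(=O)C[C@@H](c3ccc(O)cc3)O4)cc2)Oc2cc(O)cc(O)c21 | target

**Step count**

Total: 18 steps. Longest linear sequence: 12 steps (1–7, 13, 14, 15, 17, 18).

**Steps most likely to fail**

1. Step 13 (the new annulation). The C4a aryl anion may be captured by a proton or a silyl group before it reaches the amide carbonyl, which would leave the open aryl ether. The alkoxide may attack the sulfonyl sulfur of the triflate instead of the aryne. If the tetrahedral adduct collapses early, base could open ring C and erode C2. The fallback uses only known reaction types; it sets out from carbamate 8 and returns at 24. Carbamate 8 is lithiated as in step 6 (through 9 and 10) and the aryllithium is acylated with N-methoxy-N-methylacetamide. Acidic work-up of the N-silyl aryl ketone F1 gives the ortho-acetyl carbamate F2. DBU/Et2NH in MeCN releases the 2-hydroxyacetophenone F3. Condensation with DMF-DMA gives the enaminone F4, which acetic acid closes to the chromone F5. Conjugate addition of commercial 4-(methoxymethoxy)phenylboronic acid under Pd(OCOCF3)2/(R)-t-BuPyOx, as in step 17, then sets C2 under ligand control and gives 24.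

2. Step 17. Protodeboronation of the valuable boronic acid 26 may outrun insertion of the chromone. β-Oxygen elimination from the palladium enolate would open the new ring, and facial selectivity may be poor on this large aryl group. The fallback leaves the electrophilic divalent-palladium manifold for a nucleophilic aryl complex of monovalent rhodium (Hayashi–Miyaura 1,4-addition): [Rh(OH)(cod)]2 with a chiral diene or an electron-poor chiral bisphosphine in aqueous dioxane without added base, ligand enantiomer chosen for 2S. It sets out from 26 and 28 and returns at 29; no compound outside the list is made (F0).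

3. Step 1. Transmetalation and C–O bond formation at the di-ortho-substituted, electron-poor phenoxide may be slow, so that homocoupling and protodeboronation consume boronic acid 2. The fallback replaces copper-mediated oxidative coupling by metal-free ligand coupling at hypervalent iodine: the phenoxide of 1 (t-BuOK, THF, 23 °C) is arylated with bis(4-chlorophenyl)iodonium tetrafluoroborate. It sets out from 1 and returns at 3; no compound outside the list is made (F0).

**Further compounds**

F1 | step 13 | 2-acetyl-4-(4-chlorophenoxy)-3,5-bis(methoxymethoxy)phenyl N-(tert-butyldimethylsilyl)-N-isopropylcarbamate (not isolated) | CC(C)N(C(=O)Oc1cc(OCOC)c(Oc2ccc(Cl)cc2)c(OCOC)c1C(C)=O)[Si](C)(C)C(C)(C)C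
F2 | step 13 | 2-acetyl-4-(4-chlorophenoxy)-3,5-bis(methoxymethoxy)phenyl N-isopropylcarbamate | CC(C)NC(=O)Oc1cc(OCOC)c(Oc2ccc(Cl)cc2)c(OCOC)c1C(C)=O
F3 | step 13 | 1-[3-(4-chlorophenoxy)-6-hydroxy-2,4-bis(methoxymethoxy)phenyl]ethanone | CC(=O)c1c(O)cc(OCOC)c(Oc2ccc(Cl)cc2)c1OCOC
F4 | step 13 | (E)-1-[3-(4-chlorophenoxy)-6-hydroxy-2,4-bis(methoxymethoxy)phenyl]-3-(dimethylamino)prop-2-en-1-one | CN(C)/C=C/C(=O)c1c(O)cc(OCOC)c(Oc2ccc(Cl)cc2)c1OCOC
F5 | step 13 | 6-(4-chlorophenoxy)-5,7-bis(methoxymethoxy)-4H-chromen-4-one | O=c1ccoc2cc(OCOC)c(Oc3ccc(Cl)cc3)c(OCOC)c12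
F0 | step 17 | none | none
F0 | step 1 | none | none
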